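Don't scale product by time while starting material is still growing out of a dissolving solid. Scale it by the exposure E instead: the time integral of c(starting material), as a share of the charge.

the same everywhere: solid substrate 0.96 M; gas phase 200 mM (held)

| charge | catalyst | remark | time |
|---|---|---|---|
| delta | 0.1 mol% | run made earlier |  |
| epsilon | 0.15 mol% | run made earlier |  |
| flask | 0.2 mol% |  | 3.0 min |

| run | time / min | product / % | starting material / % | solid substrate / % |
|---|---|---|---|---|
| delta | 0.333 | 0 | 12.3 | 86.8 |
| delta | 0.667 | 0.8 | 23.4 | 76.3 |
| delta | 1.00 | 1.1 | 32.5 | 68.1 |
| delta | 1.33 | 1.5 | 39.1 | 60.6 |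
| delta | 1.50 | 1.8 | 42.1 | 56.6 |
| delta | 2.00 | 2.9 | 48.7 | 49.2 |
| delta | 2.50 | 3.4 | 53.2 | 42.8 |
| epsilon | 0.167 | 0 | 6.4 | 94.6 |
| epsilon | 0.333 | 0.8 | 12.9 | 87.5 |
| epsilon | 0.667 | 0.3 | 24.1 | 77.2 |
| epsilon | 1.00 | 2.0 | 30.8 | 67.2 |
| epsilon | 1.33 | 2.1 | 37.4 | 60.2 |
| epsilon | 2.00 | 4.1 | 47.5 | 48.9 |
| epsilon | 2.50 | 6.4 | 53.2 | 42.1 |

(standard deviation of a reading: 0.5 percentage points)

- solid, in amounts per volume of the solution: solid substrate
- at the start none of the gas phase is in solution
- at the start none of the solid substrate is in solution
- a reading or a percentage of product counts all its forms, free or not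
- the concentration of product that is asked is that of its free form alone
- starting material means what is dissolved; the solid is not counted in it

- concentration of product (only what is free in solution, in the first phase) at 3.0 min, in M
- concentration of starting material at 3.0 min, in M
- concentration of solid substrate at 3.0 min, in M
- concentration of dissolved gas at 3.0 min, in M

Turn the question round. For starting material to fall in this flask, its drain over the catalyst must exceed the feed from the solid. The delta run gives the exposure up to its last reading, and starting material in the epsilon run matches it there:

E(early part) = 0.596 min; E = 0.850 min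

Pool the product of both runs, divide by their pooled loading and by E, and scale to this flask's loading. That gives the drain constant, a pseudo-first-order constant for loss of starting material:

k = 0.0922 min⁻¹; half-life = 7.52 min

Feed, the last loss of solid held steady, is 0.132 min⁻¹. My reckoning goes round twice:

first round: product 10.3%
solid 35.8%, starting material 53.9%
once more: product 10.3%
drain over feed: 0.376

So this flask stands well short of the turn. I expect 0.0990 M product, bound forms counted, and 0.517 M starting material.

The forecast says 0.092 M, 0.51 M, 0.36 M and 0.18 M, on the ground that “Product rises slightly faster than linearly and scales at least with catalyst”. Its starting material lies a little below mine; its product is the free form, while mine counts bound forms too.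

The flask gives 0.0937 M, 0.529 M, 0.338 M and 0.185 M.

    starting material + dissolved gas + catalyst → catalyst + product (k = 4.45 M⁻² s⁻¹)
    gas phase ⇌ dissolved gas, rate k2*(csat - [dissolved gas]) (kL = 0.0495 s⁻¹)
    solid substrate ⇌ starting material, rate k3*(cs3 - [starting material]) while solid is left; crystals form when [starting material] > cs3 (solubility = 0.710 M, k = 0.00952 s⁻¹)
    catalyst + product ⇌ idle complex (K = 3.30 M⁻¹, k = 0.0162 M⁻¹ s⁻¹)

In this flask, the half-life of starting material by the catalytic step at 3.00 min is 7.9 min, longer than the 3.0 min of the run. The forecast's 0.51 M of starting material would be wrong for a much later reading: this flask left until 30.0 min shows 0 M solid substrate and 0.282 M starting material.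

Read the same flask at 2.0 min: k times the early exposure gives 5.50% product. The computed value is 5.15%, all its forms counted.

The numbers in the tables stem from a simulated flask from invented constants; the scatter is artificial.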